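**Plan**
Locants (germacrane numbering): C1 ketone carbon, C2 the furanone =CH, C3 its O-bearing sp2 carbon, C4 (carries C15H2OH), C5, C6 (lactone O–CH), C7, C8 (angelate), C9, C10 (carries the C14 methyl and the furanone oxygen O10), C11=C13 methylene, C12 lactone carbonyl.
Retrosynthetic cuts, in order: O10–C3 (furanone opened to the 4-hydroxy-2-ynone C10(OH)–C1≡C2–C3=O); C2–C3 (ten-membered ring opened to an iodoalkyne aldehyde); C4–C15, the C8 ester and C11=C13; C5–C6 with the lactone C–O; C7–C8; C9–C10.
Forward: one linear chain grown from ynone 1 (C9–C10 allylation, C7–C8 aldol, C5–C6 allylation); the γ-lactone ring closes first, the carbocycle C1–C10 second by the C2–C3 bond, the furanone ring (O10, C10, C1, C2, C3) last by transannular cycloisomerisation.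
Enabling feature: the ethynyl group on the tertiary carbinol C10. C2 is an sp carbon that can be metalated and added to the C3 aldehyde, and the resulting C10(OH)–C1≡C2–C3 unit already holds every atom and the oxidation pattern of the furanone ring.
Stereochemistry: C10 from a catalytic asymmetric ketone allylboration; C7 and C8 from a D-proline anti cross-aldol; C6 from Felkin–Anh plus 1,3-anti substrate control; C4 from diarylprolinol silyl ether enamine catalysis; the (Z)-ester from angelic acid.
The target is (4S,6R,7S,8R,10S) in these locants; the C3 carbinol centre formed in the ring closure is removed by oxidation.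

Key step: step 13

Assumption: in step 1 the alkynyl group of 1 is taken to play the role of the aryl group of aryl methyl ketones, so that the (R)-diol catalyst delivers the (S)-carbinol; if the facial sense proves opposite, the (S)-diol is used.

Step 1
Reactants: 1 4-(trimethylsilyl)but-3-yn-2-one; 2 allylboronic acid diisopropyl ester
Product: 3 (S)-3-methyl-1-(trimethylsilyl)hex-5-en-1-yn-3-ol
Conditions: (R)-3,3'-dibromo-1,1'-bi-2-naphthol (15 mol %), PhMe/PhCF3 3:1, −35 °C; aq NaHCO3
Reagents that add atoms: none
Why: Chiral-diol-catalysed asymmetric allylboration of a ketone, in which the binaphthol-bound allylboronate adds through a closed chair transition state to one face of the ynone carbonyl and thereby sets the C10 carbinol centre under catalyst control.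

Step 2
Reactants: 3 (S)-3-methyl-1-(trimethylsilyl)hex-5-en-1-yn-3-ol
Product: 4 triethylsilyl ether of 3
Conditions: Et3SiOTf, 2,6-lutidine, CH2Cl2, 0 °C
Reagents that add atoms: triethylsilyl trifluoromethanesulfonate CC[Si](CC)(CC)OS(=O)(=O)C(F)(F)F
Why: Silyl triflate silylation of the hindered tertiary alcohol, which removes the retro-aldol and dehydration pathways open to the β-hydroxy aldehyde made next.

Step 3
Reactants: 4 triethylsilyl ether of 3
Product: 5 (S)-3-methyl-3-(triethylsilyloxy)-5-(trimethylsilyl)pent-4-ynal
Conditions: O3, CH2Cl2, −78 °C; then PPh3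
Reagents that add atoms: ozone [O-][O+]=O
Why: Ozonolysis with reductive work-up, in which the terminal alkene reacts far faster with ozone than the silyl-capped alkyne, so that C8 is unveiled as the aldehyde with the C10 centre untouched.

Step 4
Reactants: 5 (S)-3-methyl-3-(triethylsilyloxy)-5-(trimethylsilyl)pent-4-ynal; 6 methyl 4-oxobutanoate
Product: 7 methyl (3R,4R,6S)-3-formyl-4-hydroxy-6-methyl-6-(triethylsilyloxy)-8-(trimethylsilyl)oct-7-ynoate
Conditions: D-proline (20 mol %), DMF, 4 °C, 6 added by syringe pump
Reagents that add atoms: none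
Why: Proline-catalysed direct cross-aldol reaction of two aldehydes, in which only the unhindered donor 6 forms the enamine, the neopentyl-type aldehyde 5 serves as acceptor, and the acid-directed enamine transition state of D-proline should give the anti aldol with C7 and C8 set by the catalyst.

Step 5
Reactants: 7 anti-aldol aldehyde
Product: 8 C8 tert-butyldimethylsilyl ether of 7
Conditions: tBuMe2SiOTf, 2,6-lutidine, CH2Cl2, −78 °C
Reagents that add atoms: tert-butyldimethylsilyl trifluoromethanesulfonate CC(C)(C)[Si](C)(C)OS(=O)(=O)C(F)(F)F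
Why: Low-temperature silylation of the secondary C8 hydroxyl with the silyl triflate, which prevents lactonisation of O8 onto the ester and provides the β-silyloxy group needed for the next stereocontrol.

Step 6
Reactants: 8 β-silyloxy aldehyde; 9 allyltrimethylsilane
Product: 11 allyl lactone (C6,C7-trans γ-lactone), via hydroxy ester 10 (not isolated)
Conditions: BF3·OEt2, CH2Cl2, −78 °C; aq NaHCO3; then pyridinium p-toluenesulfonate (cat), PhMe, 60 °C
Reagents that add atoms: none
Why: Hosomi–Sakurai allylation through an open transition state in which Felkin–Anh control from C7 and 1,3-anti induction from the C8 silyloxy group act in the same sense to set C6, after which the only free hydroxyl (O6) closes the trans-disubstituted γ-lactone onto the methyl ester under mild acid.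

Step 7
Reactants: 11 allyl lactone
Product: 14 α-methylene lactone, via Mannich base 12 (not isolated), via ammonium iodide 13 (not isolated)
Conditions: LiN(iPr)2, THF, −78 °C; Eschenmoser's salt, −78 to 0 °C; then iodomethane, MeOH, rt; then aq NaHCO3, CH2Cl2
Reagents that add atoms: dimethylmethyleneiminium iodide (Eschenmoser's salt) C=[N+](C)C.[I-]; iodomethane CI (its methyl group is carried only by intermediate 13)
Why: Mannich reaction of the lactone lithium enolate with the iminium salt, followed by exhaustive N-methylation and base-induced β-elimination of trimethylamine, installs the exocyclic C11=C13 methylene, the transient C11 centre being destroyed.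

Step 8
Reactants: 14 α-methylene lactone
Product: 15 diol (free C8 and C10 hydroxyls)
Conditions: HF·pyridine, pyridine, THF, 0 °C to rt
Reagents that add atoms: none
Why: Fluoride-mediated cleavage of the two O–Si bonds under buffered conditions that should leave the C(sp)–Si bond and the methylene lactone intact.

Step 9
Reactants: 15 diol; 16 angelic acid ((Z)-2-methylbut-2-enoic acid)
Product: 17 C8 angelate
Conditions: 16, 2,4,6-trichlorobenzoyl chloride, Et3N, PhMe, rt; then 15, PhMe, 80 °C
Reagents that add atoms: none
Why: Yamaguchi esterification by way of the mixed anhydride, run without 4-(dimethylamino)pyridine so that the (Z)-geometry of the acid is kept, in which the tertiary propargylic C10 hydroxyl is too hindered to compete and C8 reacts with retention.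

Step 10
Reactants: 17 C8 angelate
Product: 18 C3 aldehyde
Conditions: PdCl2(PhCN)2 (10 mol %), CuCl2·2H2O (10 mol %), AgNO2 (5 mol %), O2 (1 atm), tBuOH/MeNO2 15:1, rt
Reagents that add atoms: dioxygen O=O
Why: Nitrite-modified aldehyde-selective Wacker oxidation, with anti-Markovnikov oxypalladation of the only electron-rich terminal alkene assisted by the homoallylic lactone oxygen, while the conjugated methylene, the trisubstituted enoate and the silyl alkyne bind divalent palladium poorly.

Step 11
Reactants: 18 C3 aldehyde
Product: 20 silyloxymethyl aldehyde, via hydroxy aldehyde 19 (not isolated)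
Conditions: aq HCHO (37 %), (R)-α,α-diphenylprolinol trimethylsilyl ether (20 mol %), pH 7 phosphate buffer, PhMe, 4 °C; then Et3SiCl, imidazole, CH2Cl2, 0 °C
Reagents that add atoms: formaldehyde C=O; chlorotriethylsilane CC[Si](Cl)(CC)CC
Why: Enamine-catalysed α-hydroxymethylation (crossed aldol with formaldehyde) in which the bulky diphenyl(silyloxy)methyl group of the catalyst shields one enamine face and so sets C4, the labile β-hydroxy aldehyde being capped at once as its primary triethylsilyl ether.

Step 12
Reactants: 20 silyloxymethyl aldehyde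
Product: 21 iodoalkyne aldehyde
Conditions: N-iodosuccinimide, AgNO3 (10 mol %), acetone, rt, dark
Reagents that add atoms: N-iodosuccinimide O=C1CCC(=O)N1I
Why: Silver-catalysed iododesilylation of the alkynylsilane by N-iodosuccinimide (through the silver acetylide) should give the 1-iodoalkyne under neutral conditions that leave the α-branched aldehyde and all stereocentres untouched.

Step 13
Reactants: 21 iodoalkyne aldehyde
Product: 22 cyclodecynol (C3 epimers)
Conditions: CrCl2 (10 equiv), NiCl2 (10 mol %), THF/DMF 3:1, rt, 21 added by syringe pump to 2 mM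
Reagents that add atoms: none
Why: Two equivalents of CrCl2, with NiCl2 relaying the insertion, reduce the C(sp)–iodine bond of 21 to an alkynylchromium dichloride at C2, which adds to the chromium-bound aldehyde carbon C3 and forms the C2–C3 bond. The closest known reaction type is the Nozaki–Hiyama–Kishi closure of iodoalkyne aldehydes to nine- and ten-membered cycloalkynols. The ten-membered carbocycle C1–C10 closes in a 10-exo-trig mode, the carbonyl oxygen staying outside the new ring. The new carbinol centre at C3 is not controlled and need not be, since step 14 removes it. The step needs ring closure to outrun oligomerisation and needs attack at the aldehyde alone: high dilution, the trans-fused lactone, the fully substituted C10 and the rod-like C10–C1≡C2 unit (no transannular hydrogens) favour closure, and organochromium reagents of trivalent chromium add neither to esters, lactones or enoates nor are they quenched by the free C10 hydroxyl. The product carries O10, C1≡C2 and C3 in the arrangement that oxidation turns into the open form of the furanone.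

Step 14
Reactants: 22 cyclodecynol
Product: 23 cyclic 4-hydroxy-2-ynone
Conditions: Dess–Martin periodinane, NaHCO3, CH2Cl2, 0 °C
Reagents that add atoms: none
Why: Dess–Martin oxidation of both C3 epimers of the secondary propargylic alcohol converges on one ynone under buffered conditions that spare the tertiary alcohol, the silyl ether and both enoates.

Step 15
Reactants: 23 cyclic 4-hydroxy-2-ynone
Product: 25 target, via silyl furanone 24 (not isolated)
Conditions: (Ph3P)AuNTf2 (5 mol %), moist PhMe, rt; then HF·pyridine, THF, 0 °C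
Reagents that add atoms: none
Why: Cycloisomerisation of the 4-hydroxy-2-ynone to the 3(2H)-furanone catalysed by monovalent gold (conjugate hydration at C1 by adventitious water, 5-exo-trig attack of O10 on the C3 carbonyl and loss of water) is followed in the same flask by fluoride cleavage of the primary silyl ether, and no stereocentre is touched.

**Compound list**
1 | 4-(trimethylsilyl)but-3-yn-2-one | CC(=O)C#C[Si](C)(C)C | starting material
2 | allylboronic acid diisopropyl ester | C=CCB(OC(C)C)OC(C)C | starting material
3 | (S)-3-methyl-1-(trimethylsilyl)hex-5-en-1-yn-3-ol | C=CC[C@](C)(O)C#C[Si](C)(C)C | intermediate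
4 | (S)-triethyl{[3-methyl-1-(trimethylsilyl)hex-5-en-1-yn-3-yl]oxy}silane | C=CC[C@](C)(O[Si](CC)(CC)CC)C#C[Si](C)(C)C | intermediate
5 | (S)-3-methyl-3-(triethylsilyloxy)-5-(trimethylsilyl)pent-4-ynal | O=CC[C@](C)(O[Si](CC)(CC)CC)C#C[Si](C)(C)C | intermediate
6 | methyl 4-oxobutanoate | COC(=O)CCC=O | starting material
7 | methyl (3R,4R,6S)-3-formyl-4-hydroxy-6-methyl-6-(triethylsilyloxy)-8-(trimethylsilyl)oct-7-ynoate (C7,C8-anti aldol) | O=C[C@H](CC(=O)OC)[C@H](O)C[C@](C)(O[Si](CC)(CC)CC)C#C[Si](C)(C)C | intermediate
8 | methyl (3R,4R,6S)-4-(tert-butyldimethylsilyloxy)-3-formyl-6-methyl-6-(triethylsilyloxy)-8-(trimethylsilyl)oct-7-ynoate | O=C[C@H](CC(=O)OC)[C@H](O[Si](C)(C)C(C)(C)C)C[C@](C)(O[Si](CC)(CC)CC)C#C[Si](C)(C)C | intermediate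
9 | allyltrimethylsilane | C=CC[Si](C)(C)C | starting material
10 | hydroxy ester: C6 homoallylic alcohol (O6 syn to the C7 side chain, anti to O8), methyl ester at C12, C8 OTBS, C10 OTES | C=CC[C@@H](O)[C@H](CC(=O)OC)[C@H](O[Si](C)(C)C(C)(C)C)C[C@](C)(O[Si](CC)(CC)CC)C#C[Si](C)(C)C | intermediate
11 | allyl lactone: C6,C7-trans γ-butyrolactone with allyl on C6 and the C8(OTBS)–C9–C10(Me)(OTES)–C≡C–SiMe3 chain on C7; C6, C7, C8, C10 configured as in 25 | C=CC[C@H]1OC(=O)C[C@@H]1[C@H](O[Si](C)(C)C(C)(C)C)C[C@](C)(O[Si](CC)(CC)CC)C#C[Si](C)(C)C | intermediate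
12 | Mannich base: 11 with a dimethylaminomethyl group on C11 (C11 epimers) | C=CC[C@H]1OC(=O)C(CN(C)C)[C@@H]1[C@H](O[Si](C)(C)C(C)(C)C)C[C@](C)(O[Si](CC)(CC)CC)C#C[Si](C)(C)C | intermediate
13 | ammonium iodide: N-methylated 12 (C11 epimers) | C=CC[C@H]1OC(=O)C(C[N+](C)(C)C)[C@@H]1[C@H](O[Si](C)(C)C(C)(C)C)C[C@](C)(O[Si](CC)(CC)CC)C#C[Si](C)(C)C.[I-] | intermediate
14 | α-methylene lactone: 11 with exocyclic C11=C13H2 | C=CC[C@H]1OC(=O)C(=C)[C@@H]1[C@H](O[Si](C)(C)C(C)(C)C)C[C@](C)(O[Si](CC)(CC)CC)C#C[Si](C)(C)C | intermediate
15 | diol: 14 with free C8 and C10 hydroxyls | C=CC[C@H]1OC(=O)C(=C)[C@@H]1[C@H](O)C[C@](C)(O)C#C[Si](C)(C)C | intermediate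
16 | angelic acid, (Z)-2-methylbut-2-enoic acid | C/C=C(/C)C(=O)O | starting material
17 | C8 angelate of 15 | C=CC[C@H]1OC(=O)C(=C)[C@@H]1[C@H](OC(=O)/C(C)=C\C)C[C@](C)(O)C#C[Si](C)(C)C | intermediate
18 | C3 aldehyde: 17 with the allyl group turned into CH2CH2CHO | O=CCC[C@H]1OC(=O)C(=C)[C@@H]1[C@H](OC(=O)/C(C)=C\C)C[C@](C)(O)C#C[Si](C)(C)C | intermediate
19 | hydroxy aldehyde: 18 with CH2OH on C4, (4S) | O=C[C@H](CO)C[C@H]1OC(=O)C(=C)[C@@H]1[C@H](OC(=O)/C(C)=C\C)C[C@](C)(O)C#C[Si](C)(C)C | intermediate
20 | silyloxymethyl aldehyde: C15 triethylsilyl ether of 19 | O=C[C@H](CO[Si](CC)(CC)CC)C[C@H]1OC(=O)C(=C)[C@@H]1[C@H](OC(=O)/C(C)=C\C)C[C@](C)(O)C#C[Si](C)(C)C | intermediate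
21 | iodoalkyne aldehyde: 20 with C2–iodine in place of C2–SiMe3 | O=C[C@H](CO[Si](CC)(CC)CC)C[C@H]1OC(=O)C(=C)[C@@H]1[C@H](OC(=O)/C(C)=C\C)C[C@](C)(O)C#CI | intermediate
22 | cyclodecynol: ten-membered ring C1–C10 with C1≡C2, C3 carbinol (epimers), free C10 hydroxyl, fused trans lactone | C=C1C(=O)O[C@@H]2C[C@@H](CO[Si](CC)(CC)CC)C(O)C#C[C@@](C)(O)C[C@@H](OC(=O)/C(C)=C\C)[C@@H]12 | intermediate
23 | cyclic 4-hydroxy-2-ynone: 22 with C3 ketone | C=C1C(=O)O[C@@H]2C[C@@H](CO[Si](CC)(CC)CC)C(=O)C#C[C@@](C)(O)C[C@@H](OC(=O)/C(C)=C\C)[C@@H]12 | intermediate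
24 | silyl furanone: C15 triethylsilyl ether of the target | C=C1C(=O)O[C@@H]2C[C@@H](CO[Si](CC)(CC)CC)C3=CC(=O)[C@](C)(C[C@@H](OC(=O)/C(C)=C\C)[C@@H]12)O3 | intermediate
25 | CNP0108636.1, (4S,6R,7S,8R,10S) in the locants above | C=C1C(=O)O[C@@H]2C[C@@H](CO)C3=CC(=O)[C@](C)(C[C@@H](OC(=O)/C(C)=C\C)[C@@H]12)O3 | target

**Totals**
Total step count: 15. Longest linear sequence: 15 steps (1 to 25).

**Steps most likely to fail**

Step 13. Intermolecular coupling and protonation of the alkynylchromium species may outrun closure of the ten-membered ring. The fallback sets out from 20 and comes back at 23. Silver-catalysed protodesilylation (AgNO3, 2,6-lutidine, acetone/H2O) should give the terminal alkyne aldehyde F1. Chlorite oxidation (NaClO2, NaH2PO4, 2-methylbut-2-ene, tBuOH/H2O) should give the carboxylic acid F2. Ethanethiol, dicyclohexylcarbodiimide and catalytic 4-(dimethylamino)pyridine should give the S-ethyl thioester F3. A high-dilution thioester–alkyne coupling of Sonogashira type (PdCl2(dppf), CuI, Et3N, DMF, 50 °C) would then forge the same C2–C3 bond at the acyl oxidation level and deliver ynone 23 directly, so that step 14 falls away.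

Step 11. The amine catalyst, or the enamine carbon C4 itself, may add to the exocyclic enoate (aza-Michael capture of the catalyst, or six-membered Michael closure from C4 to C13) faster than the enamine is hydroxymethylated. The fallback sets out from 18 and comes back at 20, and masks the enoate first. Dimethylamine (THF, 0 °C) should add to the methylene lactone to give the amino lactone F4. Hydroxymethylation and silylation as in step 11 should then give the silyl ether F6 by way of the hydroxy aldehyde F5. Iodomethane followed by aqueous NaHCO3 should regenerate the methylene group through the ammonium iodide F7 and return 20.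

Step 10. Markovnikov hydroxypalladation (giving the methyl ketone), alkene isomerisation, or binding of palladium to the silyl alkyne and the propargylic alcohol may erode the aldehyde. The fallback sets out from 17 and comes back at 18. Cross-metathesis of 17 with vinylboronic acid pinacol ester (second-generation Hoveyda–Grubbs catalyst, CH2Cl2, 40 °C) should give the (E)-alkenylboronate F8. Oxidation of the C–B bond (NaBO3·4H2O, THF/H2O) should give the enol and hence aldehyde 18.

Further compounds
F1 | step 13 | terminal alkyne aldehyde (20 with C2–H in place of C2–SiMe3) | O=C[C@H](CO[Si](CC)(CC)CC)C[C@H]1OC(=O)C(=C)[C@@H]1[C@H](OC(=O)/C(C)=C\C)C[C@](C)(O)C#C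
F2 | step 13 | carboxylic acid (C3 acid of F1) | OC(=O)[C@H](CO[Si](CC)(CC)CC)C[C@H]1OC(=O)C(=C)[C@@H]1[C@H](OC(=O)/C(C)=C\C)C[C@](C)(O)C#C
F3 | step 13 | S-ethyl thioester of F2 | CCSC(=O)[C@H](CO[Si](CC)(CC)CC)C[C@H]1OC(=O)C(=C)[C@@H]1[C@H](OC(=O)/C(C)=C\C)C[C@](C)(O)C#C
F4 | step 11 | amino lactone (dimethylamine adduct of 18 at C13, C11 epimers) | O=CCC[C@H]1OC(=O)C(CN(C)C)[C@@H]1[C@H](OC(=O)/C(C)=C\C)C[C@](C)(O)C#C[Si](C)(C)C
F5 | step 11 | hydroxy aldehyde (F4 with CH2OH on C4) | O=C[C@H](CO)C[C@H]1OC(=O)C(CN(C)C)[C@@H]1[C@H](OC(=O)/C(C)=C\C)C[C@](C)(O)C#C[Si](C)(C)C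
F6 | step 11 | silyl ether (C15 triethylsilyl ether of F5) | O=C[C@H](CO[Si](CC)(CC)CC)C[C@H]1OC(=O)C(CN(C)C)[C@@H]1[C@H](OC(=O)/C(C)=C\C)C[C@](C)(O)C#C[Si](C)(C)C
F7 | step 11 | ammonium iodide (N-methylated F6) | O=C[C@H](CO[Si](CC)(CC)CC)C[C@H]1OC(=O)C(C[N+](C)(C)C)[C@@H]1[C@H](OC(=O)/C(C)=C\C)C[C@](C)(O)C#C[Si](C)(C)C.[I-]
F8 | step 10 | (E)-alkenylboronate (pinacol boronate on C3 of the C3=C4 alkene of 17) | CC1(C)OB(/C=C/C[C@H]2OC(=O)C(=C)[C@@H]2[C@H](OC(=O)/C(C)=C\C)C[C@](C)(O)C#C[Si](C)(C)C)OC1(C)C
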